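**Retrosynthetic overview**

1. Labels: ring A (propenal arene), ring B (dioxane on A; Ca carries ring C and O3A, Cb carries CH2OH and O4A), ring C (central arene), ring D (dioxane on C; Cc carries CH2OH and O3C, Cd carries ring E and O4C), ring E (catechol); target Ca S, Cb S (trans), Cc S, Cd R (cis). The route rests on Cd: it is benzylic to ring E, bonded to O4C (the ring C oxygen para to Ca) and cis to the CH2OH on Cc, so it is a syn 2-aryloxy-1-aryl alcohol inverted once at Cd.
2. The propenal comes last, by Wittig olefination of a ring A aldehyde; ring B (trans) comes from a syn glycolate aldol adduct by C–O coupling of Ca–OH onto ring A C3–Br with retention.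
3. Ring D (cis) comes from a syn glycolate aldol adduct by Mitsunobu displacement at Cd by O4C with inversion, ring E being kept electron-poor as its bis-mesylate.
4. Both syn aryloxy alcohols come from Evans glycolate aldol reactions with the same (R)-4-benzyl auxiliary: ring C glycolate plus ring E aldehyde, then ring A glycolate plus ring C aldehyde.
5. Ring order: D (step 8), then B (step 15).

Key step: step 8

Assumption: reagent 3 is bought as the (R) enantiomer; mesylates are used on ring E instead of acyl groups because they survive the hydride steps and still keep ring E electron-poor.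

**Route**

Step 1
Reactants: 1 4-(benzyloxy)-3-hydroxybenzaldehyde
Product: 2 2-(benzyloxy)-5-(1,3-dioxolan-2-yl)phenol
Conditions: HOCH2CH2OH, p-TsOH (cat.), toluene, reflux, Dean–Stark
Reagents that add atoms: ethylene glycol, OCCO
Why: Acid-catalysed acetalisation with azeotropic removal of water should mask the aldehyde carbon (later Ca) against the enolate and hydride steps, the phenol being meta to it and so no source of acetal lability.

Step 2
Reactants: 2 2-(benzyloxy)-5-(1,3-dioxolan-2-yl)phenol; 3 (R)-4-benzyl-3-(chloroacetyl)oxazolidin-2-one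
Product: 4 (R)-4-benzyl-3-{[2-(benzyloxy)-5-(1,3-dioxolan-2-yl)phenoxy]acetyl}oxazolidin-2-one
Conditions: K2CO3, NaI (cat.), acetone, 45 °C
Reagents that add atoms: none
Why: Williamson etherification: the phenoxide O3C displaces halide from the α-halo imide (iodide exchange in the flask) to form the O3C–Cc bond, carbonate being too weak a base to enolise or open the imide.

Step 3
Reactants: 5 3,4-dihydroxybenzaldehyde
Product: 6 3,4-bis(methanesulfonyloxy)benzaldehyde
Conditions: MeSO2Cl, Et3N, CH2Cl2, 0 °C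
Reagents that add atoms: methanesulfonyl chloride, CS(=O)(=O)Cl
Why: O-sulfonylation of both phenols should give an aldehyde that is activated for the aldol addition and already carries the electron-poor ring E needed at the ring D closure.

Step 4
Reactants: 4 (R)-4-benzyl-3-{[2-(benzyloxy)-5-(1,3-dioxolan-2-yl)phenoxy]acetyl}oxazolidin-2-one; 6 3,4-bis(methanesulfonyloxy)benzaldehyde
Product: 9 (R)-4-benzyl-3-{(2R,3S)-2-[2-(benzyloxy)-5-(1,3-dioxolan-2-yl)phenoxy]-3-[3,4-bis(methanesulfonyloxy)phenyl]-3-hydroxypropanoyl}oxazolidin-2-one, via boron Z-enolate 7 (not isolated), via boron aldolate 8 (not isolated)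
Conditions: Bu2BOTf, i-Pr2NEt, CH2Cl2, −78 to 0 °C; then 6, −78 to 0 °C; pH 7 buffer, MeOH, H2O2, 0 °C
Reagents that add atoms: none
Why: Evans syn aldol: the Z boron enolate adds through a chair transition state on the face away from the benzyl group of the (R) auxiliary, which should set Cc (R in the imide, S after reduction) and Cd (S) together as the syn pair, and the acetal should hold at low temperature in the presence of the amine.

Step 5
Reactants: 9 syn aldol adduct
Product: 10 (1S,2S)-2-[2-(benzyloxy)-5-(1,3-dioxolan-2-yl)phenoxy]-1-[3,4-bis(methanesulfonyloxy)phenyl]propane-1,3-diol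
Conditions: LiBH4, MeOH, THF, 0 °C
Reagents that add atoms: none
Why: Reductive cleavage of the N-acyl oxazolidinone by LiBH4 should turn the imide carbonyl into the CH2OH group on Cc without touching Cc or Cd, and borohydride leaves aryl mesylates, the acetal and the benzyl ether intact.

Step 6
Reactants: 10 (1S,2S)-diol
Product: 11 (1S,2S)-2-[2-(benzyloxy)-5-(1,3-dioxolan-2-yl)phenoxy]-1-[3,4-bis(methanesulfonyloxy)phenyl]-3-[(tert-butyldimethylsilyl)oxy]propan-1-ol
Conditions: TBSCl, imidazole, CH2Cl2, 0 °C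
Reagents that add atoms: tert-butyldimethylsilyl chloride, CC(C)(C)[Si](C)(C)Cl
Why: Silylation with TBSCl and imidazole is selective for the primary hydroxyl over the hindered secondary benzylic one, which removes the only competing site of activation in the ring closure.

Step 7
Reactants: 11 benzyl ether
Product: 12 (1S,2S)-1-[3,4-bis(methanesulfonyloxy)phenyl]-3-[(tert-butyldimethylsilyl)oxy]-2-[5-(1,3-dioxolan-2-yl)-2-hydroxyphenoxy]propan-1-ol
Conditions: H2 (1 atm), Pd/C, EtOAc, rt
Reagents that add atoms: none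
Why: Hydrogenolysis of the aryl benzyl ether over Pd/C in a neutral aprotic solvent is much faster than that of the cyclic acetal or of the electron-poor benzylic carbinol and should free O4C–H; the product, an acid-labile acetal para to a phenol, is filtered and used at once.

Step 8
Reactants: 12 syn Cc aryl ether Cd alcohol with free O4C–H
Product: 14 (2R,3S)-2-[3,4-bis(methanesulfonyloxy)phenyl]-3-{[(tert-butyldimethylsilyl)oxy]methyl}-6-(1,3-dioxolan-2-yl)-2,3-dihydro-1,4-benzodioxine (cis), via alkoxyphosphonium phenoxide 13 (not isolated)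
Conditions: PPh3, DIAD, THF (dilute), 0 °C to rt
Reagents that add atoms: none
Why: Mitsunobu etherification: the PPh3–DIAD betaine takes the proton of O4C–H and converts Cd–OH into the alkoxyphosphonium 13, which the ring C phenoxide displaces from the rear with loss of Ph3PO. The closest known reaction type is the intramolecular Mitsunobu aryl ether synthesis from a phenol and a secondary benzylic alcohol. Ring D closes in the 6-exo-tet mode, the leaving group lying outside the new ring. Cd is the only centre that changes: it goes from S to R by inversion, so its sense is fixed by the aldol of step 4, Cc (S) is a spectator, and syn becomes cis. The step needs substitution with inversion in preference to ionisation (which would drift to the trans ring) and to loss of the Cc hydrogen (enol ether); the two mesyloxy groups make a benzylic cation on ring E poor, Cc carries CH2OTBS and no carbonyl so its hydrogen is not acidic, and the silyl cap leaves Cd–OH as the only hydroxyl that can be activated.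

Step 9
Reactants: 14 cis ring C–D–E acetal
Product: 15 (2R,3S)-2-[3,4-bis(methanesulfonyloxy)phenyl]-3-{[(tert-butyldimethylsilyl)oxy]methyl}-2,3-dihydro-1,4-benzodioxine-6-carbaldehyde
Conditions: PPTS, acetone–H2O, rt
Reagents that add atoms: water, O
Why: Mild acid hydrolysis of the aryl dioxolane should free the ring C aldehyde while the primary TBS ether and, thanks to the electron-poor ring E, the cis benzylic ether at Cd stay in place.

Step 10
Reactants: 16 3-bromo-4-hydroxybenzaldehyde; 3 (R)-4-benzyl-3-(chloroacetyl)oxazolidin-2-one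
Product: 17 (R)-4-benzyl-3-[(2-bromo-4-formylphenoxy)acetyl]oxazolidin-2-one
Conditions: K2CO3, NaI (cat.), MeCN, 50 °C
Reagents that add atoms: none
Why: Williamson etherification as in step 2 puts the ring A oxygen para to the formyl group (O4A) on the glycolate carbon that becomes Cb, and the bromine ortho to it is the later handle for closing ring B.

Step 11
Reactants: 17 ring A formyl glycolate imide
Product: 18 (R)-4-benzyl-3-{[2-bromo-4-(1,3-dioxolan-2-yl)phenoxy]acetyl}oxazolidin-2-one
Conditions: Me3SiOCH2CH2OSiMe3, Me3SiOSO2CF3 (cat.), CH2Cl2, −78 to −20 °C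
Reagents that add atoms: 1,2-bis(trimethylsilyloxy)ethane, C[Si](C)(C)OCCO[Si](C)(C)C
Why: Acetalisation with the bis-silyl ether of ethylene glycol under silyl triflate catalysis (Noyori conditions) is aprotic and cold enough to spare the imide, and it follows the O-alkylation because a dioxolane para to a free phenol would be too labile.

Step 12
Reactants: 18 ring A glycolate imide; 15 ring C–D–E aldehyde
Product: 21 (R)-4-benzyl-3-{(2R,3S)-2-[2-bromo-4-(1,3-dioxolan-2-yl)phenoxy]-3-hydroxy-3-Ar-propanoyl}oxazolidin-2-one (Ar is the benzodioxin-6-yl group of 15), via boron Z-enolate 19 (not isolated), via boron aldolate 20 (not isolated)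
Conditions: Bu2BOTf, i-Pr2NEt, CH2Cl2, −78 to 0 °C; then 15, −78 to 0 °C; pH 7 buffer, MeOH, H2O2, 0 °C
Reagents that add atoms: none
Why: Second Evans syn aldol with the same (R) auxiliary: the Z boron enolate 19 adds to aldehyde 15 through the chair transition state and should set Cb (R in the imide, S after reduction) and Ca (S) as the syn pair under reagent control that overrides the remote centres of ring D.

Step 13
Reactants: 21 syn aldol adduct
Product: 22 (1S,2S)-1-Ar-2-[2-bromo-4-(1,3-dioxolan-2-yl)phenoxy]propane-1,3-diol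
Conditions: LiBH4, MeOH, THF, 0 °C
Reagents that add atoms: none
Why: Reductive removal of the oxazolidinone as in step 5 gives the CH2OH group on Cb and leaves the aryl bromide, mesylates, silyl ether and acetal untouched.

Step 14
Reactants: 22 (1S,2S)-diol
Product: 23 (1S,2S)-1-Ar-2-[2-bromo-4-(1,3-dioxolan-2-yl)phenoxy]-3-[(triisopropylsilyl)oxy]propan-1-ol
Conditions: TIPSCl, imidazole, DMF, 0 °C to rt
Reagents that add atoms: triisopropylsilyl chloride, CC(C)[Si](Cl)(C(C)C)C(C)C
Why: Selective silylation of the primary hydroxyl with the bulky TIPS group, chosen because it should not migrate to the neighbouring alkoxide under the basic conditions of the next step.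

Step 15
Reactants: 23 bromo aryl ether with free Ca–OH
Product: 24 (2S,3S)-3-Ar-6-(1,3-dioxolan-2-yl)-2-{[(triisopropylsilyl)oxy]methyl}-2,3-dihydro-1,4-benzodioxine (trans ring B)
Conditions: Pd(OAc)2 (cat.), 2-(di-tert-butylphosphino)-1,1'-binaphthyl, Cs2CO3, toluene, 80 °C
Reagents that add atoms: none
Why: Palladium-catalysed intramolecular aryl etherification (Buchwald–Hartwig C–O coupling): zerovalent palladium inserts into the ring A C3–Br bond, the Ca alkoxide binds and the bulky phosphine drives C–O reductive elimination ahead of β-hydride loss, so ring B closes at the aryl carbon with Ca (S) and Cb (S) untouched and the syn pair becomes the trans ring, while the TIPS cap blocks closure through the primary oxygen and the carbonate base spares the mesylates.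

Step 16
Reactants: 24 bis-mesylate
Product: 25 as 24 but with ring E as the free catechol
Conditions: LiN(i-Pr)2, THF, −78 to 0 °C; aq. NH4Cl
Reagents that add atoms: none
Why: Cleavage of aryl mesylates with lithium amide base: deprotonation of the S-methyl group and loss of sulfene release both phenoxides at low temperature, where silyl ethers, the acetal and both dioxane rings should persist, and hot alkali that could open ring D through a quinone methide is avoided.

Step 17
Reactants: 25 catechol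
Product: 26 as 24 but with ring E as the bis(tert-butyldimethylsilyl) ether
Conditions: TBSCl, imidazole, DMF, rt
Reagents that add atoms: tert-butyldimethylsilyl chloride, CC(C)(C)[Si](C)(C)Cl
Why: Standard silylation of the catechol gives aryl silyl ethers that tolerate the acetal hydrolysis and the olefination and leave in the same final operation as the alkyl silyl ethers.

Step 18
Reactants: 26 ring A dioxolane
Product: 27 ring A 6-carbaldehyde corresponding to 26
Conditions: PPTS, acetone–H2O, rt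
Reagents that add atoms: water, O
Why: Hydrolysis of the ring A dioxolane, which is activated by the para ring oxygen O4A, should proceed under conditions too mild to cleave aryl or primary alkyl silyl ethers or to ionise the benzylic ethers at Ca and Cd.

Step 19
Reactants: 27 ring A aldehyde
Product: 28 (E)-propenal corresponding to 27
Conditions: Ph3P=CHCHO, toluene, 80 °C
Reagents that add atoms: (triphenylphosphoranylidene)acetaldehyde, O=CC=P(c1ccccc1)(c1ccccc1)c1ccccc1
Why: Wittig olefination with the stabilised formyl ylide extends the aryl aldehyde by two carbons directly to the enal, the E geometry following from the reversible addition of a stabilised ylide.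

Step 20
Reactants: 28 fully silylated enal
Product: 29 CNP0302404.1
Conditions: Bu4NF, AcOH, THF, 0 °C to rt
Reagents that add atoms: none
Why: Fluoride-mediated cleavage of all four silyl ethers, buffered with AcOH so that neither the enal, the catechol nor the cis benzylic aryl ether at Cd (para to a free phenol) is exposed to base.

**Compound list**

1 | 4-(benzyloxy)-3-hydroxybenzaldehyde | O=Cc1ccc(OCc2ccccc2)c(O)c1 | starting material
2 | 2-(benzyloxy)-5-(1,3-dioxolan-2-yl)phenol | Oc1cc(C2OCCO2)ccc1OCc1ccccc1 | intermediate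
3 | (R)-4-benzyl-3-(chloroacetyl)oxazolidin-2-one | O=C(CCl)N1[C@H](Cc2ccccc2)COC1=O | starting material
4 | (R)-4-benzyl-3-{[2-(benzyloxy)-5-(1,3-dioxolan-2-yl)phenoxy]acetyl}oxazolidin-2-one (ring C glycolate imide) | O=C(COc1cc(C2OCCO2)ccc1OCc1ccccc1)N1[C@H](Cc2ccccc2)COC1=O | intermediate
5 | 3,4-dihydroxybenzaldehyde | O=Cc1ccc(O)c(O)c1 | starting material
6 | 3,4-bis(methanesulfonyloxy)benzaldehyde | O=Cc1ccc(OS(C)(=O)=O)c(OS(C)(=O)=O)c1 | intermediate
7 | Z dibutylboron enolate of 4 (not isolated) | CCCCB(CCCC)O/C(=C\Oc1cc(C2OCCO2)ccc1OCc1ccccc1)N1[C@H](Cc2ccccc2)COC1=O | intermediate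
8 | O-dibutylboron aldolate of 9 (not isolated) | O1CCOC1c1ccc(OCc2ccccc2)c(c1)O[C@@H](C(=O)N1[C@H](Cc2ccccc2)COC1=O)[C@H](c1ccc(OS(C)(=O)=O)c(OS(C)(=O)=O)c1)OB(CCCC)CCCC | intermediate
9 | (R)-4-benzyl-3-{(2R,3S)-2-[2-(benzyloxy)-5-(1,3-dioxolan-2-yl)phenoxy]-3-[3,4-bis(methanesulfonyloxy)phenyl]-3-hydroxypropanoyl}oxazolidin-2-one | O1CCOC1c1ccc(OCc2ccccc2)c(c1)O[C@@H](C(=O)N1[C@H](Cc2ccccc2)COC1=O)[C@H](c1ccc(OS(C)(=O)=O)c(OS(C)(=O)=O)c1)O | intermediate
10 | (1S,2S)-2-[2-(benzyloxy)-5-(1,3-dioxolan-2-yl)phenoxy]-1-[3,4-bis(methanesulfonyloxy)phenyl]propane-1,3-diol | O1CCOC1c1ccc(OCc2ccccc2)c(c1)O[C@@H](CO)[C@H](c1ccc(OS(C)(=O)=O)c(OS(C)(=O)=O)c1)O | intermediate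
11 | (1S,2S)-2-[2-(benzyloxy)-5-(1,3-dioxolan-2-yl)phenoxy]-1-[3,4-bis(methanesulfonyloxy)phenyl]-3-[(tert-butyldimethylsilyl)oxy]propan-1-ol | O1CCOC1c1ccc(OCc2ccccc2)c(c1)O[C@@H](CO[Si](C)(C)C(C)(C)C)[C@H](c1ccc(OS(C)(=O)=O)c(OS(C)(=O)=O)c1)O | intermediate
12 | (1S,2S)-1-[3,4-bis(methanesulfonyloxy)phenyl]-3-[(tert-butyldimethylsilyl)oxy]-2-[5-(1,3-dioxolan-2-yl)-2-hydroxyphenoxy]propan-1-ol (key-step precursor) | O1CCOC1c1ccc(O)c(c1)O[C@@H](CO[Si](C)(C)C(C)(C)C)[C@H](c1ccc(OS(C)(=O)=O)c(OS(C)(=O)=O)c1)O | intermediate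
13 | Cd alkoxytriphenylphosphonium phenoxide of 12 (zwitterion, not isolated) | [O-]c1ccc(C2OCCO2)cc1O[C@@H](CO[Si](C)(C)C(C)(C)C)[C@H](c1ccc(OS(C)(=O)=O)c(OS(C)(=O)=O)c1)O[P+](c1ccccc1)(c1ccccc1)c1ccccc1 | intermediate
14 | (2R,3S)-2-[3,4-bis(methanesulfonyloxy)phenyl]-3-{[(tert-butyldimethylsilyl)oxy]methyl}-6-(1,3-dioxolan-2-yl)-2,3-dihydro-1,4-benzodioxine (cis, key-step product) | O1CCOC1c1ccc2c(c1)O[C@@H](CO[Si](C)(C)C(C)(C)C)[C@@H](c1ccc(OS(C)(=O)=O)c(OS(C)(=O)=O)c1)O2 | intermediate
15 | (2R,3S)-2-[3,4-bis(methanesulfonyloxy)phenyl]-3-{[(tert-butyldimethylsilyl)oxy]methyl}-2,3-dihydro-1,4-benzodioxine-6-carbaldehyde | O=Cc1ccc2c(c1)O[C@@H](CO[Si](C)(C)C(C)(C)C)[C@@H](c1ccc(OS(C)(=O)=O)c(OS(C)(=O)=O)c1)O2 | intermediate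
16 | 3-bromo-4-hydroxybenzaldehyde | O=Cc1ccc(O)c(Br)c1 | starting material
17 | (R)-4-benzyl-3-[(2-bromo-4-formylphenoxy)acetyl]oxazolidin-2-one | O=Cc1ccc(OCC(=O)N2[C@H](Cc3ccccc3)COC2=O)c(Br)c1 | intermediate
18 | (R)-4-benzyl-3-{[2-bromo-4-(1,3-dioxolan-2-yl)phenoxy]acetyl}oxazolidin-2-one (ring A glycolate imide) | Brc1cc(C2OCCO2)ccc1OCC(=O)N1[C@H](Cc2ccccc2)COC1=O | intermediate
19 | Z dibutylboron enolate of 18 (not isolated) | CCCCB(CCCC)O/C(=C\Oc1ccc(C2OCCO2)cc1Br)N1[C@H](Cc2ccccc2)COC1=O | intermediate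
20 | O-dibutylboron aldolate of 21 (not isolated) | Brc1cc(C2OCCO2)ccc1O[C@@H](C(=O)N1[C@H](Cc2ccccc2)COC1=O)[C@@H](OB(CCCC)CCCC)c1ccc2c(c1)O[C@@H](CO[Si](C)(C)C(C)(C)C)[C@@H](c1ccc(OS(C)(=O)=O)c(OS(C)(=O)=O)c1)O2 | intermediate
21 | (R)-4-benzyl-3-{(2R,3S)-2-[2-bromo-4-(1,3-dioxolan-2-yl)phenoxy]-3-hydroxy-3-Ar-propanoyl}oxazolidin-2-one, Ar = (2R,3S)-2-[3,4-bis(methanesulfonyloxy)phenyl]-3-{[(tert-butyldimethylsilyl)oxy]methyl}-2,3-dihydro-1,4-benzodioxin-6-yl | Brc1cc(C2OCCO2)ccc1O[C@@H](C(=O)N1[C@H](Cc2ccccc2)COC1=O)[C@@H](O)c1ccc2c(c1)O[C@@H](CO[Si](C)(C)C(C)(C)C)[C@@H](c1ccc(OS(C)(=O)=O)c(OS(C)(=O)=O)c1)O2 | intermediate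
22 | (1S,2S)-1-Ar-2-[2-bromo-4-(1,3-dioxolan-2-yl)phenoxy]propane-1,3-diol (Ar as in 21) | Brc1cc(C2OCCO2)ccc1O[C@@H](CO)[C@@H](O)c1ccc2c(c1)O[C@@H](CO[Si](C)(C)C(C)(C)C)[C@@H](c1ccc(OS(C)(=O)=O)c(OS(C)(=O)=O)c1)O2 | intermediate
23 | (1S,2S)-1-Ar-2-[2-bromo-4-(1,3-dioxolan-2-yl)phenoxy]-3-[(triisopropylsilyl)oxy]propan-1-ol (Ar as in 21) | Brc1cc(C2OCCO2)ccc1O[C@@H](CO[Si](C(C)C)(C(C)C)C(C)C)[C@@H](O)c1ccc2c(c1)O[C@@H](CO[Si](C)(C)C(C)(C)C)[C@@H](c1ccc(OS(C)(=O)=O)c(OS(C)(=O)=O)c1)O2 | intermediate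
24 | (2S,3S)-3-Ar-6-(1,3-dioxolan-2-yl)-2-{[(triisopropylsilyl)oxy]methyl}-2,3-dihydro-1,4-benzodioxine (Ar as in 21; trans ring B, cis ring D) | O1CCOC1c1ccc2c(c1)O[C@@H](c1ccc3c(c1)O[C@@H](CO[Si](C)(C)C(C)(C)C)[C@@H](c1ccc(OS(C)(=O)=O)c(OS(C)(=O)=O)c1)O3)[C@H](CO[Si](C(C)C)(C(C)C)C(C)C)O2 | intermediate
25 | as 24 with ring E as free 3,4-dihydroxyphenyl | O1CCOC1c1ccc2c(c1)O[C@@H](c1ccc3c(c1)O[C@@H](CO[Si](C)(C)C(C)(C)C)[C@@H](c1ccc(O)c(O)c1)O3)[C@H](CO[Si](C(C)C)(C(C)C)C(C)C)O2 | intermediate
26 | as 24 with ring E as 3,4-bis[(tert-butyldimethylsilyl)oxy]phenyl | O1CCOC1c1ccc2c(c1)O[C@@H](c1ccc3c(c1)O[C@@H](CO[Si](C)(C)C(C)(C)C)[C@@H](c1ccc(O[Si](C)(C)C(C)(C)C)c(O[Si](C)(C)C(C)(C)C)c1)O3)[C@H](CO[Si](C(C)C)(C(C)C)C(C)C)O2 | intermediate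
27 | ring A 6-carbaldehyde corresponding to 26 (Ca S, Cb S, Cc S, Cd R) | O=Cc1ccc2c(c1)O[C@@H](c1ccc3c(c1)O[C@@H](CO[Si](C)(C)C(C)(C)C)[C@@H](c1ccc(O[Si](C)(C)C(C)(C)C)c(O[Si](C)(C)C(C)(C)C)c1)O3)[C@H](CO[Si](C(C)C)(C(C)C)C(C)C)O2 | intermediate
28 | (E)-propenal corresponding to 27, fully silylated | O=C/C=C/c1ccc2c(c1)O[C@@H](c1ccc3c(c1)O[C@@H](CO[Si](C)(C)C(C)(C)C)[C@@H](c1ccc(O[Si](C)(C)C(C)(C)C)c(O[Si](C)(C)C(C)(C)C)c1)O3)[C@H](CO[Si](C(C)C)(C(C)C)C(C)C)O2 | intermediate
29 | CNP0302404.1, (E)-3-[(2S,3S)-3-{(2R,3S)-2-(3,4-dihydroxyphenyl)-3-(hydroxymethyl)-2,3-dihydro-1,4-benzodioxin-6-yl}-2-(hydroxymethyl)-2,3-dihydro-1,4-benzodioxin-6-yl]prop-2-enal | O=C/C=C/c1ccc2c(c1)O[C@@H](c1ccc3c(c1)O[C@@H](CO)[C@@H](c1ccc(O)c(O)c1)O3)[C@H](CO)O2 | target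

**Step count**

Total steps: 20. Longest linear sequence: 17 (steps 1, 2, 4 to 9, 12 to 20).

**Steps most likely to fail**

Step 8. The activated carbinol at Cd may ionise in part, which would erode the inversion and let the ring drift to the trans isomer, or it may lose the Cc hydrogen to give an enol ether. The fallback separates activation from displacement and sets out from 12. The phenol is acetylated selectively (Ac2O, Et3N, CH2Cl2, 0 °C) to the ring C aryl acetate F1. The Cd hydroxyl is then mesylated with retention (MeSO2Cl, Et3N, CH2Cl2, −20 °C) to the benzylic mesylate F2. Treatment with K2CO3 in MeOH–THF at 0 °C should remove the acetate, and the phenoxide O4C set free should displace the mesylate with inversion. This comes back to the route at 14.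

Step 15. The palladium alkoxide at the secondary benzylic carbon Ca may lose a β-hydride faster than it forms the C–O bond, which would give the aryl ketone and the debrominated arene. The fallback closes the other bond of ring B and sets out from 23. Miyaura borylation (B2pin2, PdCl2(dppf), KOAc, dioxane, 80 °C), in which no alkoxide is formed, should give the pinacol boronate F3. Oxidation (NaBO3, THF–H2O, rt) should give the ring A phenol F4. Camphorsulfonic acid (cat.) with 4 Å molecular sieves in CH2Cl2 at 0 °C should ionise Ca–OH, helped by the para oxygen O4C of ring C, and O3A–H should capture the cation under thermodynamic control to give the trans ring with Cb unchanged. Ring D is protected from the acid by its electron-poor ring E. This comes back to the route at 24.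

Step 19. Olefination of the electron-rich aldehyde may be slow, and the product enal may react a second time with the ylide to give the dienal. The fallback builds the enal in three operations and sets out from 27. Horner–Wadsworth–Emmons olefination ((EtO)2P(O)CH2CO2Et, NaH, THF, 0 °C) should give the ethyl (E)-cinnamate F5. Reduction with i-Bu2AlH (CH2Cl2, −78 °C) should give the (E)-cinnamyl alcohol F6. Oxidation of the allylic alcohol with MnO2 (CH2Cl2, rt) comes back to the route at 28.

**Further compounds**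

F1 | step 8 | 2-{[(1S,2S)-1-[3,4-bis(methanesulfonyloxy)phenyl]-3-[(tert-butyldimethylsilyl)oxy]-1-hydroxypropan-2-yl]oxy}-4-(1,3-dioxolan-2-yl)phenyl acetate | O1CCOC1c1ccc(OC(C)=O)c(c1)O[C@@H](CO[Si](C)(C)C(C)(C)C)[C@H](c1ccc(OS(C)(=O)=O)c(OS(C)(=O)=O)c1)O
F2 | step 8 | Cd methanesulfonate of F1 | O1CCOC1c1ccc(OC(C)=O)c(c1)O[C@@H](CO[Si](C)(C)C(C)(C)C)[C@H](c1ccc(OS(C)(=O)=O)c(OS(C)(=O)=O)c1)OS(C)(=O)=O
F3 | step 15 | pinacol boronate corresponding to 23 (Bpin in place of Br) | CC1(C)OB(OC1(C)C)c1cc(C2OCCO2)ccc1O[C@@H](CO[Si](C(C)C)(C(C)C)C(C)C)[C@@H](O)c1ccc2c(c1)O[C@@H](CO[Si](C)(C)C(C)(C)C)[C@@H](c1ccc(OS(C)(=O)=O)c(OS(C)(=O)=O)c1)O2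
F4 | step 15 | phenol corresponding to 23 (OH in place of Br) | Oc1cc(C2OCCO2)ccc1O[C@@H](CO[Si](C(C)C)(C(C)C)C(C)C)[C@@H](O)c1ccc2c(c1)O[C@@H](CO[Si](C)(C)C(C)(C)C)[C@@H](c1ccc(OS(C)(=O)=O)c(OS(C)(=O)=O)c1)O2
F5 | step 19 | ethyl (E)-propenoate corresponding to 27 | CCOC(=O)/C=C/c1ccc2c(c1)O[C@@H](c1ccc3c(c1)O[C@@H](CO[Si](C)(C)C(C)(C)C)[C@@H](c1ccc(O[Si](C)(C)C(C)(C)C)c(O[Si](C)(C)C(C)(C)C)c1)O3)[C@H](CO[Si](C(C)C)(C(C)C)C(C)C)O2
F6 | step 19 | (E)-prop-2-en-1-ol corresponding to 27 | OC/C=C/c1ccc2c(c1)O[C@@H](c1ccc3c(c1)O[C@@H](CO[Si](C)(C)C(C)(C)C)[C@@H](c1ccc(O[Si](C)(C)C(C)(C)C)c(O[Si](C)(C)C(C)(C)C)c1)O3)[C@H](CO[Si](C(C)C)(C(C)C)C(C)C)O2
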